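**Retrosynthetic overview**

- Cyclohexene numbering: C1 (aroyl), C2 (flavon-6-yl), C3=C4(CH3), C5H2, C6 (2,4-dihydroxyphenyl). The same labels are kept for these carbons in all precursors. The last operation is removal of eight methoxymethyl groups.
- Key disconnection: the cyclohexene is folded back to a 2-methyl-2-[(E)-styryl]cyclobutyl aryl ketone, with ring C1–C4–C5–C6 and C2=C3 outside the ring. A 1,3-shift of C1 from C4 to C2 enlarges the four-membered ring by two carbons. The styrene is made in the same flask by a Heck reaction of a 6-iodoflavone with the vinylcyclobutane.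
- Enabling feature: C1 is alpha to the aryl ketone (acceptor). C2 is allylic to C3=C4 and benzylic to the 5,7,8a-trioxygenated ring A of the flavone (donor). C1–C2, and likewise C1–C4 in the cyclobutane, is therefore a push–pull bond; ring strain drives the migration, and the quaternary centre C4 hands its chirality to C2.
- The vinylcyclobutyl ketone comes from (S)-2-methyl-2-vinylcyclobutanone (gold-catalysed enlargement of an allenylcyclopropanol), a Shapiro/Weinreb acylation (aroyl) and a rhodium-catalysed asymmetric 1,4-arylation (C6). The iodoflavone comes from phloroacetophenone and 2,4-dihydroxybenzaldehyde by Claisen–Schmidt condensation, oxidative cyclisation and 5-OH-directed iodination.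
- Ring order: benzene rings bought; pyranone ring C of the flavone; cyclopropane to cyclobutane; cyclobutane to cyclohexene last.

Key step: step 18

Assumption: the ligand antipode written in step 11 is the one expected to give the drawn configuration. If the sense of induction is the opposite, the other antipode is used.

**Route**

Step 1
Reactants: 1 resorcinol
Product: 2 1,3-bis(methoxymethoxy)benzene
Conditions: NaH, MOMCl, DMF, 0 °C to rt
Reagents that add atoms: chloromethyl methyl ether, COCCl
Why: Williamson-type O-alkylation of both phenoxides installs acetal ethers that direct ortho-lithiation and survive the organometallic steps.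

Step 2
Reactants: 2 1,3-bis(methoxymethoxy)benzene; 3 1-bromo-3-methylbut-2-ene (prenyl bromide)
Product: 5 1,3-bis(methoxymethoxy)-2-(3-methylbut-2-en-1-yl)benzene, via 2,6-bis(methoxymethoxy)phenyllithium 4 (not isolated)
Conditions: n-BuLi, THF, 0 °C; then 3, −78 °C to rt
Reagents that add atoms: none
Why: Directed ortho-metalation occurs at the position flanked by both acetal oxygens, and the aryllithium displaces the primary allylic bromide (SN2).

Step 3
Reactants: 5 1,3-bis(methoxymethoxy)-2-(3-methylbut-2-en-1-yl)benzene; 6 N-methoxy-N-methylcarbamoyl chloride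
Product: 8 N-methoxy-N-methyl-2,4-bis(methoxymethoxy)-3-(3-methylbut-2-en-1-yl)benzamide, via 2,4-bis(methoxymethoxy)-3-prenylphenyllithium 7 (not isolated)
Conditions: n-BuLi, TMEDA, THF, 0 °C; then 6, −78 °C to 0 °C
Reagents that add atoms: none
Why: A second directed ortho-metalation next to an acetal oxygen, followed by acylation with the carbamoyl chloride, gives the Weinreb amide in one flask.

Step 4
Reactants: 9 4-bromoresorcinol
Product: 10 1-bromo-2,4-bis(methoxymethoxy)benzene
Conditions: NaH, MOMCl, DMF, 0 °C to rt
Reagents that add atoms: chloromethyl methyl ether, COCCl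
Why: Williamson-type O-alkylation protects both phenols before the halogen–metal exchange.

Step 5
Reactants: 10 1-bromo-2,4-bis(methoxymethoxy)benzene
Product: 13 [2,4-bis(methoxymethoxy)phenyl]boronic acid, via 2,4-bis(methoxymethoxy)phenyllithium 11 (not isolated), via lithium aryl(triisopropoxy)borate 12 (not isolated)
Conditions: n-BuLi, THF, −78 °C; B(OiPr)3, −78 °C to rt; dilute aq HCl to pH 5
Reagents that add atoms: triisopropyl borate, CC(C)OB(OC(C)C)OC(C)C; water, O
Why: Bromine–lithium exchange, borylation and mild hydrolysis form the standard route to an arylboronic acid and leave the acetals intact at this pH.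

Step 6
Reactants: 14 (1-ethoxycyclopropoxy)trimethylsilane
Product: 15 1-ethoxycyclopropan-1-ol
Conditions: MeOH, rt, then evaporation
Reagents that add atoms: none
Why: Methanolysis of the silyl ether frees the stable ethyl hemiketal of cyclopropanone.

Step 7
Reactants: 15 1-ethoxycyclopropan-1-ol; 16 1-bromobut-2-yne
Product: 19 1-(buta-2,3-dien-2-yl)cyclopropan-1-ol, via but-2-yn-1-ylzinc bromide 17 (not isolated), via cyclopropanone 18 (not isolated)
Conditions: 16, Zn, LiCl, THF, 0 °C; separately 15, MeMgBr (1 equiv), THF, 0 to 40 °C; solutions combined, 0 °C to rt; aq NH4Cl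
Reagents that add atoms: none
Why: The magnesium hemiketalate collapses to cyclopropanone, which the propargylic zinc reagent attacks through its substituted terminus (SE2' Barbier-type addition) to give the 1-methylallenyl carbinol.

Step 8
Reactants: 19 1-(buta-2,3-dien-2-yl)cyclopropan-1-ol
Product: 20 (S)-2-ethenyl-2-methylcyclobutan-1-one
Conditions: xylyl-MeO-BIPHEP(AuCl)2 (2.5 mol %, the ligand antipode that gives (S)-20), NaB[3,5-(CF3)2C6H3]4 (5 mol %), ClCH2CH2Cl, −30 °C
Reagents that add atoms: none
Why: Cationic monovalent gold activates the allene and triggers a semipinacol-type 1,2-shift of a cyclopropane carbon (the known enantioselective ring expansion of 1-allenylcyclopropanols), and the chiral bisphosphine selects the face of the allene carbon that becomes the quaternary centre C4.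

Step 9
Reactants: 20 (S)-2-ethenyl-2-methylcyclobutan-1-one
Product: 21 N'-[(2S)-2-ethenyl-2-methylcyclobutylidene]-2,4,6-triisopropylbenzenesulfonohydrazide
Conditions: 2,4,6-triisopropylbenzenesulfonohydrazide, THF, rt
Reagents that add atoms: 2,4,6-triisopropylbenzenesulfonohydrazide, CC(C)c1cc(C(C)C)c(S(=O)(=O)NN)c(C(C)C)c1
Why: Condensation of the strained, reactive ketone with the hindered sulfonyl hydrazide gives the hydrazone for the Shapiro reaction without touching C4.

Step 10
Reactants: 21 the trisylhydrazone; 8 the Weinreb amide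
Product: 23 [2,4-bis(methoxymethoxy)-3-(3-methylbut-2-en-1-yl)phenyl][(4S)-4-ethenyl-4-methylcyclobut-1-en-1-yl]methanone, via (4S)-4-ethenyl-4-methylcyclobut-1-enyllithium 22 (not isolated)
Conditions: n-BuLi (2.1 equiv), THF–TMEDA, −78 to 0 °C; then 8, −78 to −20 °C; aq NH4Cl
Reagents that add atoms: none
Why: In the Shapiro reaction deprotonation is possible only on the CH2 side because C4 is quaternary, and the resulting cyclobutenyllithium stops at the enone in the Weinreb ketone synthesis.

Step 11
Reactants: 23 the cyclobutenyl aryl ketone; 13 [2,4-bis(methoxymethoxy)phenyl]boronic acid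
Product: 24 [2,4-bis(methoxymethoxy)-3-(3-methylbut-2-en-1-yl)phenyl]{(1R,2S,4S)-4-[2,4-bis(methoxymethoxy)phenyl]-2-ethenyl-2-methylcyclobutyl}methanone (aryl cis to vinyl; aroyl trans to both)
Conditions: [RhCl(C2H4)2]2 (2.5 mol %), (R,R)-2,5-diphenylbicyclo[2.2.2]octa-2,5-diene (5.5 mol %), KOH (0.5 equiv, aq), 1,4-dioxane, 30 °C
Reagents that add atoms: none
Why: The Hayashi–Miyaura 1,4-addition, known for cyclobutene-1-carboxylates, sets C6 under control of the chiral diene ligand because methyl and vinyl on the remote C4 give almost no substrate bias, and protonation or equilibration of the enolate places the aroyl group at C1 trans to the new aryl group.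

Step 12
Reactants: 25 2,4,6-trihydroxyacetophenone
Product: 26 1-[2,6-dihydroxy-4-(methoxymethoxy)phenyl]ethan-1-one
Conditions: MOMCl (1.05 equiv), diisopropylethylamine (1.1 equiv), CH2Cl2–THF, 0 °C
Reagents that add atoms: chloromethyl methyl ether, COCCl
Why: Only the 4-OH is free of the hydrogen bond to the acetyl group, so it is the most acidic and most nucleophilic site and is alkylated selectively.

Step 13
Reactants: 27 2,4-dihydroxybenzaldehyde
Product: 28 2,4-bis(methoxymethoxy)benzaldehyde
Conditions: NaH, MOMCl, DMF, 0 °C to rt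
Reagents that add atoms: chloromethyl methyl ether, COCCl
Why: Full deprotonation with NaH allows Williamson-type alkylation of the chelated 2-OH as well.

Step 14
Reactants: 26 the mono-protected acetophenone; 28 2,4-bis(methoxymethoxy)benzaldehyde
Product: 29 (E)-1-[2,6-dihydroxy-4-(methoxymethoxy)phenyl]-3-[2,4-bis(methoxymethoxy)phenyl]prop-2-en-1-one
Conditions: KOH (50 % aq), EtOH, rt; then dilute HCl to pH 6
Reagents that add atoms: none
Why: Claisen–Schmidt condensation gives the E-chalcone, and any flavanone formed from it by ring closure is equally suited to the next step.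

Step 15
Reactants: 29 the chalcone
Product: 31 5-hydroxy-7-(methoxymethoxy)-2-[2,4-bis(methoxymethoxy)phenyl]-4H-chromen-4-one, via flavanone 30 (not isolated)
Conditions: I2 (10 mol %), DMSO, 110 °C
Reagents that add atoms: none
Why: Oxa-Michael closure followed by iodine-catalysed dehydrogenation with DMSO as terminal oxidant is the standard chalcone-to-flavone conversion, and it leaves the second ortho hydroxyl as the free 5-OH.

Step 16
Reactants: 31 the 5-hydroxyflavone
Product: 32 5-hydroxy-6-iodo-7-(methoxymethoxy)-2-[2,4-bis(methoxymethoxy)phenyl]-4H-chromen-4-one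
Conditions: BnMe3N ICl2, CaCO3, CH2Cl2–MeOH, rt
Reagents that add atoms: benzyltrimethylammonium dichloroiodate, C[N+](C)(C)Cc1ccccc1.Cl[I-]Cl
Why: Electrophilic iodination with this reagent is known to go ortho to the free 5-OH of 5,7-dioxygenated flavones (C6), and the phloroglucinol-type ring A is more activated than the resorcinol-type ring B attached to the electron-poor C2.

Step 17
Reactants: 32 the 6-iodo-5-hydroxyflavone
Product: 33 6-iodo-5,7-bis(methoxymethoxy)-2-[2,4-bis(methoxymethoxy)phenyl]-4H-chromen-4-one
Conditions: NaH, MOMCl, DMF, 0 °C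
Reagents that add atoms: chloromethyl methyl ether, COCCl
Why: Alkylation of the sodium salt caps the chelated 5-OH with a small group, so that no phenol can trap the allyl cation as a chromene in the key step.

Step 18
Reactants: 24 the vinylcyclobutyl aryl ketone; 33 the protected 6-iodoflavone
Product: 35 octakis(methoxymethyl) ether of the target with (1R,2S,6S)-cyclohex-3-ene core, via E-styrylcyclobutyl ketone 34 (not isolated)
Conditions: Pd(OAc)2 (10 mol %), P(o-tol)3 (20 mol %), Ag2CO3 (0.6 equiv), toluene, 80 °C; then (CF3)2CHOH added (4 volumes), 40 °C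
Reagents that add atoms: none
Why: Proposed new method: a Heck reaction of aryl iodide 33 at the monosubstituted vinyl group of 24 (the quaternary carbon allows beta-hydride loss only toward the arene) should give the E-styrylcyclobutane 34, in which the C1–C4 bond joins the carbon alpha to the aryl ketone (acceptor) to a tertiary carbon that is allylic and, through the new styrene, conjugated with the trioxygenated flavone ring A (donor). In the strongly hydrogen-bonding, ionising and non-nucleophilic solvent (CF3)2CHOH this strained push–pull bond should heterolyse to a tethered enol(ate)/1-aryl-3-methylallyl cation pair that recloses at the distal allyl terminus C2, so that the ring C1–C4–C5–C6 takes up C2 and C3 and becomes the cyclohexene with C3=C4 in place (net suprafacial 1,3-shift, 6-endo attack of the enol carbon on the allyl cation, driven by release of about 26 kcal/mol of ring strain). The closest known reaction types are the thermal, Lewis-acid and cation-radical vinylcyclobutane-to-cyclohexene rearrangements and the opening of donor–acceptor cyclopropanes and cyclobutanes in this solvent, whereas the tandem with a Heck coupling and the reliance on a single ketone acceptor are new. C6 is untouched; C2 is set by chirality transfer from the quaternary centre C4, because C1 leaves and re-bonds on the same face of the allyl unit in the only rotamer (C2 syn to C5) that can give a cis ring alkene, and with the styryl group trans to the aroyl group this places flavonyl and aroyl cis; C1 migrates with retention and is in any case the thermodynamically preferred epimer (aroyl trans to the C6 aryl). The step needs cleavage of C1–C4 and not C4–C5 (only C1 carries the acceptor), C-closure rather than O-closure (the dihydropyran from O-closure is an allyl vinyl ether that would reach the same product by Claisen rearrangement), ring closure faster than cycloreversion to chalcone and diene (favoured by the low temperature and the two-atom tether) and Heck selectivity for the vinyl over the prenyl alkene (mono- against trisubstituted).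

Step 19
Reactants: 35 the octakis(methoxymethyl) ether
Product: 36 target CNP0270206.1
Conditions: HCl (3 M aq), MeOH–THF, 45 °C
Reagents that add atoms: none
Why: Acid-catalysed transacetalisation to methanol removes all eight methoxymethyl groups under conditions commonly tolerated by prenylated polyphenols, and no stereocentre is touched as long as the temperature stays too low for re-ionisation of the C1–C2 bond.

**Compound list**

1 | resorcinol | Oc1cccc(O)c1 | starting material
2 | 1,3-bis(methoxymethoxy)benzene | COCOc1cccc(OCOC)c1 | intermediate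
3 | 1-bromo-3-methylbut-2-ene (prenyl bromide) | CC(C)=CCBr | starting material
4 | 2,6-bis(methoxymethoxy)phenyllithium | [Li]c1c(OCOC)cccc1OCOC | intermediate
5 | 1,3-bis(methoxymethoxy)-2-(3-methylbut-2-en-1-yl)benzene | CC(C)=CCc1c(OCOC)cccc1OCOC | intermediate
6 | N-methoxy-N-methylcarbamoyl chloride | CON(C)C(=O)Cl | starting material
7 | 2,4-bis(methoxymethoxy)-3-(3-methylbut-2-en-1-yl)phenyllithium | [Li]c1ccc(OCOC)c(CC=C(C)C)c1OCOC | intermediate
8 | N-methoxy-N-methyl-2,4-bis(methoxymethoxy)-3-(3-methylbut-2-en-1-yl)benzamide | CON(C)C(=O)c1ccc(OCOC)c(CC=C(C)C)c1OCOC | intermediate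
9 | 4-bromoresorcinol | Oc1ccc(Br)c(O)c1 | starting material
10 | 1-bromo-2,4-bis(methoxymethoxy)benzene | COCOc1ccc(Br)c(OCOC)c1 | intermediate
11 | 2,4-bis(methoxymethoxy)phenyllithium | [Li]c1ccc(OCOC)cc1OCOC | intermediate
12 | lithium [2,4-bis(methoxymethoxy)phenyl]triisopropoxyborate | [Li+].CC(C)O[B-](OC(C)C)(OC(C)C)c1ccc(OCOC)cc1OCOC | intermediate
13 | [2,4-bis(methoxymethoxy)phenyl]boronic acid | OB(O)c1ccc(OCOC)cc1OCOC | intermediate
14 | (1-ethoxycyclopropoxy)trimethylsilane | CCOC1(O[Si](C)(C)C)CC1 | starting material
15 | 1-ethoxycyclopropan-1-ol | CCOC1(O)CC1 | intermediate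
16 | 1-bromobut-2-yne | CC#CCBr | starting material
17 | but-2-yn-1-ylzinc bromide | CC#CC[Zn]Br | intermediate
18 | cyclopropanone | O=C1CC1 | intermediate
19 | 1-(buta-2,3-dien-2-yl)cyclopropan-1-ol | C=C=C(C)C1(O)CC1 | intermediate
20 | (S)-2-ethenyl-2-methylcyclobutan-1-one | O=C1CC[C@@]1(C)C=C | intermediate
21 | N'-[(2S)-2-ethenyl-2-methylcyclobutylidene]-2,4,6-triisopropylbenzenesulfonohydrazide | CC(C)c1cc(C(C)C)c(S(=O)(=O)NN=C2CC[C@@]2(C)C=C)c(C(C)C)c1 | intermediate
22 | [(4S)-4-ethenyl-4-methylcyclobut-1-en-1-yl]lithium | [Li]C1=CC[C@@]1(C)C=C | intermediate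
23 | [2,4-bis(methoxymethoxy)-3-(3-methylbut-2-en-1-yl)phenyl][(4S)-4-ethenyl-4-methylcyclobut-1-en-1-yl]methanone | CC(C)=CCc1c(OCOC)ccc(C(=O)C2=CC[C@@]2(C)C=C)c1OCOC | intermediate
24 | [2,4-bis(methoxymethoxy)-3-(3-methylbut-2-en-1-yl)phenyl]{(1R,2S,4S)-4-[2,4-bis(methoxymethoxy)phenyl]-2-ethenyl-2-methylcyclobutyl}methanone | CC(C)=CCc1c(OCOC)ccc(C(=O)[C@H]2[C@](C)(C=C)C[C@@H]2c2ccc(OCOC)cc2OCOC)c1OCOC | intermediate
25 | 2,4,6-trihydroxyacetophenone | CC(=O)c1c(O)cc(O)cc1O | starting material
26 | 1-[2,6-dihydroxy-4-(methoxymethoxy)phenyl]ethan-1-one | CC(=O)c1c(O)cc(OCOC)cc1O | intermediate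
27 | 2,4-dihydroxybenzaldehyde | O=Cc1ccc(O)cc1O | starting material
28 | 2,4-bis(methoxymethoxy)benzaldehyde | O=Cc1ccc(OCOC)cc1OCOC | intermediate
29 | (E)-1-[2,6-dihydroxy-4-(methoxymethoxy)phenyl]-3-[2,4-bis(methoxymethoxy)phenyl]prop-2-en-1-one | O=C(/C=C/c1ccc(OCOC)cc1OCOC)c1c(O)cc(OCOC)cc1O | intermediate
30 | 5-hydroxy-7-(methoxymethoxy)-2-[2,4-bis(methoxymethoxy)phenyl]chroman-4-one (racemic) | O=C1CC(c2ccc(OCOC)cc2OCOC)Oc2cc(OCOC)cc(O)c21 | intermediate
31 | 5-hydroxy-7-(methoxymethoxy)-2-[2,4-bis(methoxymethoxy)phenyl]-4H-chromen-4-one | O=c1cc(-c2ccc(OCOC)cc2OCOC)oc2cc(OCOC)cc(O)c12 | intermediate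
32 | 5-hydroxy-6-iodo-7-(methoxymethoxy)-2-[2,4-bis(methoxymethoxy)phenyl]-4H-chromen-4-one | O=c1cc(-c2ccc(OCOC)cc2OCOC)oc2cc(OCOC)c(I)c(O)c12 | intermediate
33 | 6-iodo-5,7-bis(methoxymethoxy)-2-[2,4-bis(methoxymethoxy)phenyl]-4H-chromen-4-one | O=c1cc(-c2ccc(OCOC)cc2OCOC)oc2cc(OCOC)c(I)c(OCOC)c12 | intermediate
34 | [2,4-bis(methoxymethoxy)-3-prenylphenyl]{(1R,2S,4S)-4-[2,4-bis(methoxymethoxy)phenyl]-2-methyl-2-[(E)-2-(protected flavon-6-yl)ethenyl]cyclobutyl}methanone | CC(C)=CCc1c(OCOC)ccc(C(=O)[C@H]2[C@](C)(/C=C/c3c(OCOC)cc4oc(-c5ccc(OCOC)cc5OCOC)cc(=O)c4c3OCOC)C[C@@H]2c2ccc(OCOC)cc2OCOC)c1OCOC | intermediate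
35 | octakis(methoxymethyl) ether of the target, (1R,2S,6S)-2-(flavon-6-yl)-4-methyl-6-arylcyclohex-3-en-1-yl aryl ketone | CC(C)=CCc1c(OCOC)ccc(C(=O)[C@H]2[C@@H](c3c(OCOC)cc4oc(-c5ccc(OCOC)cc5OCOC)cc(=O)c4c3OCOC)C=C(C)C[C@@H]2c2ccc(OCOC)cc2OCOC)c1OCOC | intermediate
36 | CNP0270206.1, 6-{(1S,5S,6R)-6-[2,4-dihydroxy-3-(3-methylbut-2-en-1-yl)benzoyl]-5-(2,4-dihydroxyphenyl)-3-methylcyclohex-2-en-1-yl}-2-(2,4-dihydroxyphenyl)-5,7-dihydroxy-4H-chromen-4-one | CC(C)=CCc1c(O)ccc(C(=O)[C@H]2[C@@H](c3c(O)cc4oc(-c5ccc(O)cc5O)cc(=O)c4c3O)C=C(C)C[C@@H]2c2ccc(O)cc2O)c1O | target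

**Step count**

Total step count: 19.
Longest linear sequence: 8 steps (6, 7, 8, 9, 10, 11, 18, 19).

**Steps most likely to fail**

1. Step 18 (Proposed new method).
   - What may go wrong: the styrylcyclobutane may persist after the solvent change. It may break down by cycloreversion. The ion pair may lose its facial memory by rotation about C4–C5, which erodes the cis relation at C1/C2.
   - Fallback: setting out from 24 and 33, the Heck coupling is run alone (same palladium system, toluene, no fluorinated alcohol) and 34 is isolated. Its ring is then enlarged by the known cation-radical (hole-catalysed) vinylcyclobutane rearrangement with tris(4-bromophenyl)aminium hexachloroantimonate and 2,6-di-tert-butylpyridine in CH2Cl2 at 0 °C. Ionisation of the electron-rich styrene weakens the allylic C1–C4 bond, and this reaction type runs suprafacially with retention at low temperature. The route is rejoined at 35.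

2. Step 19.
   - What may go wrong: prolonged acid may cause ketalisation of the ketone by the two flanking ortho phenols, cyclisation of the prenyl group onto a neighbouring phenol, or re-ionisation of the C1–C2 bond with epimerisation at C2.
   - Fallback: the protecting groups are exchanged before the ring is built, so that the last step is a mild base treatment.
   - Setting out from 24, HCl in MeOH gives the free tetraphenol vinylcyclobutyl ketone F1. Ac2O and pyridine turn it into the tetraacetate vinylcyclobutyl ketone F2.
   - Setting out from 32, HCl in MeOH gives 6-iodo-5,7,2',4'-tetrahydroxyflavone F3, and acetylation gives 6-iodoflavone tetraacetate F4.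
   - Coupling of F2 and F4 under the conditions of step 18 passes through the octaacetate styrylcyclobutyl ketone F5 and gives the target octaacetate F6. The enlargement stage is run warmer because acetoxy groups are weaker donors.
   - K2CO3 in MeOH at 0 °C then rejoins the route at 36.

3. Step 11.
   - What may go wrong: insertion of the ortho-substituted aryl–rhodium species may be slow, with competing protodeboronation, or facial selectivity at C6 may be poor.
   - Fallback: setting out from 23 and from aryllithium 11 (made from 10 as in step 5), the aryl group is delivered as the Gilman reagent lithium bis[2,4-bis(methoxymethoxy)phenyl]cuprate F7 (11, CuBr·SMe2, Et2O–THF, −78 °C).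
   - Because C4 is already enantiomerically defined, the two C6 epimers that may form are diastereomers. After equilibration of C1 with DBU they are separated by chromatography, and the isomer with aryl cis to vinyl is 24, where the route is rejoined.

**Further compounds**

F0 | step 18 | none | none
F1 | step 19 | [2,4-dihydroxy-3-(3-methylbut-2-en-1-yl)phenyl][(1R,2S,4S)-4-(2,4-dihydroxyphenyl)-2-ethenyl-2-methylcyclobutyl]methanone | CC(C)=CCc1c(O)ccc(C(=O)[C@H]2[C@](C)(C=C)C[C@@H]2c2ccc(O)cc2O)c1O
F2 | step 19 | tetraacetate of F1 | CC(C)=CCc1c(OC(C)=O)ccc(C(=O)[C@H]2[C@](C)(C=C)C[C@@H]2c2ccc(OC(C)=O)cc2OC(C)=O)c1OC(C)=O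
F3 | step 19 | 2-(2,4-dihydroxyphenyl)-5,7-dihydroxy-6-iodo-4H-chromen-4-one | O=c1cc(-c2ccc(O)cc2O)oc2cc(O)c(I)c(O)c12
F4 | step 19 | tetraacetate of F3 | O=c1cc(-c2ccc(OC(C)=O)cc2OC(C)=O)oc2cc(OC(C)=O)c(I)c(OC(C)=O)c12
F5 | step 19 | octaacetate analogue of 34, (1R,2S,4S)-E-styrylcyclobutyl ketone | CC(C)=CCc1c(OC(C)=O)ccc(C(=O)[C@H]2[C@](C)(/C=C/c3c(OC(C)=O)cc4oc(-c5ccc(OC(C)=O)cc5OC(C)=O)cc(=O)c4c3OC(C)=O)C[C@@H]2c2ccc(OC(C)=O)cc2OC(C)=O)c1OC(C)=O
F6 | step 19 | octaacetate of the target | CC(C)=CCc1c(OC(C)=O)ccc(C(=O)[C@H]2[C@@H](c3c(OC(C)=O)cc4oc(-c5ccc(OC(C)=O)cc5OC(C)=O)cc(=O)c4c3OC(C)=O)C=C(C)C[C@@H]2c2ccc(OC(C)=O)cc2OC(C)=O)c1OC(C)=O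
F7 | step 11 | lithium bis[2,4-bis(methoxymethoxy)phenyl]cuprate | [Li+].COCOc1ccc([Cu-]c2ccc(OCOC)cc2OCOC)c(OCOC)c1
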